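**Retrosynthetic overview**

1. Target ⇒ E-selective cross-metathesis between a 2-vinyl furo[3,2-b]pyranone core and the anti-diol monobenzoate side chain (side chain from ethanol and acrolein dibenzoate by iridium-catalysed benzoyloxyallylation).
2. Tetrahydrofuran ring (formed second) ⇒ cis-5-hydroxy-6-[(Z)-butadienyl]-5,6-dihydropyran-2-one: hydroxyl-directed epoxidation of the Z-alkene, then 5-endo opening of the cis-vinyl epoxide by the same hydroxyl in the same flask (diene → epoxide → furanopyranone, as proposed for altholactone-type lactones); this sets C2 and C3.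
3. Z-diene ⇒ enyne (semi-hydrogenation); cis-hydroxyl ⇒ ketone reduction of a pyran-2,5-dione.
4. Pyranone ring (formed first) ⇒ furan as a latent (Z)-4-oxo-2-enal: oxidative unmasking, closure of the carbinol oxygen onto C1 (the bond that polyketide off-loading lactonisation makes), oxidation of the lactol to the lactone.
5. Furyl carbinol ⇒ furfural + but-1-en-3-yne by catalytic asymmetric alkynylation; this one stereocentre controls all ring stereocentres.

Assumption: the SMILES is read literally (all-cis 2S,3R,3aR,7aR bicycle, 3S,4R side chain); in the two catalytic asymmetric steps the ligand antipode is the one that gives the stated product (checked once by Mosher ester analysis); but-1-en-3-yne is bought as its commercial solution.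

**Route**

Step 1
Reactants: 1 furfural (furan-2-carbaldehyde); 2 but-1-en-3-yne (vinylacetylene)
Product: 4 (1R)-1-(furan-2-yl)pent-4-en-2-yn-1-ol, via zinc acetylide 3 (not isolated)
Conditions: Me2Zn (3 equiv), ProPhenol (10 mol %), Ph3PO (20 mol %), toluene, 0 °C; then H2O
Reagents that add atoms: none
Why: Catalytic enantioselective alkynylzinc addition to an aldehyde (zinc–ProPhenol alkynylation), in which the dinuclear zinc catalyst binds furfural and the zinc acetylide 3 and delivers the alkynyl group to one enantioface, setting the carbinol centre (the later lactone C–O carbon) as R.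

Step 2
Reactants: 4 (1R)-1-(furan-2-yl)pent-4-en-2-yn-1-ol
Product: 6 (2R,6RS)-2-(but-3-en-1-yn-1-yl)-6-hydroxy-2H-pyran-3(6H)-one, via ring-opened Z-keto-enal 5 (not isolated)
Conditions: NBS (1.1 equiv), NaHCO3, NaOAc, THF/H2O 4:1, 0 °C
Reagents that add atoms: water, O
Why: Achmatowicz oxidative ring expansion, in which bromination and hydrolysis unmask the furan as the Z-keto-enal 5 and the carbinol oxygen closes onto the aldehyde carbon to form the six-membered ring, the carbinol centre not being touched.

Step 3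
Reactants: 6 (2R,6RS)-2-(but-3-en-1-yn-1-yl)-6-hydroxy-2H-pyran-3(6H)-one
Product: 7 (6R)-6-(but-3-en-1-yn-1-yl)-2H-pyran-2,5(6H)-dione
Conditions: CrO3, H2SO4, acetone, 0 °C, 10 min
Reagents that add atoms: none
Why: Jones oxidation of the allylic lactol to the lactone, which is fast at 0 °C and leaves the enyne and the C6 centre alone when the contact time is short.

Step 4
Reactants: 7 (6R)-6-(but-3-en-1-yn-1-yl)-2H-pyran-2,5(6H)-dione
Product: 8 (5R,6R)-6-(but-3-en-1-yn-1-yl)-5-hydroxy-5,6-dihydro-2H-pyran-2-one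
Conditions: NaBH4, CeCl3·7H2O, MeOH/CH2Cl2, −78 °C
Reagents that add atoms: none
Why: Luche 1,2-reduction, in which hydride adds to the ketone of the nearly flat ene-dione ring from the face opposite the C6 substituent, so the new hydroxyl (5R) is cis to the side chain.

Step 5
Reactants: 8 (5R,6R)-6-(but-3-en-1-yn-1-yl)-5-hydroxy-5,6-dihydro-2H-pyran-2-one
Product: 9 (5R,6R)-6-[(1Z)-buta-1,3-dien-1-yl]-5-hydroxy-5,6-dihydro-2H-pyran-2-one
Conditions: H2 (1 atm), Pd/CaCO3 poisoned with Pb(OAc)2, quinoline, EtOAc, 0 °C, stopped at 1 equiv H2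
Reagents that add atoms: none
Why: Lindlar semi-hydrogenation, in which syn addition of hydrogen to the alkyne gives the 1Z-diene while the conjugated lactone alkene and the terminal vinyl group react much more slowly.

Step 6
Reactants: 9 (5R,6R)-6-[(1Z)-buta-1,3-dien-1-yl]-5-hydroxy-5,6-dihydro-2H-pyran-2-one
Product: 11 (2S,3R,3aR,7aR)-2-ethenyl-3-hydroxy-2,3,3a,7a-tetrahydro-5H-furo[3,2-b]pyran-5-one, via cis-vinyl epoxide 10 (not isolated)
Conditions: VO(acac)2 (5 mol %), t-BuOOH (1.5 equiv, decane), CH2Cl2, 0 °C to rt; then CSA (20 mol %), rt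
Reagents that add atoms: tert-butyl hydroperoxide, CC(C)(C)OO
Why: Hydroxyl-directed vanadium-catalysed epoxidation of a homoallylic alcohol followed by acid-promoted 5-endo epoxide-opening etherification at a vinyl-activated carbon: with C6–H eclipsing the Z-alkene (allylic 1,3-strain) the pentavalent vanadium alkylperoxide bound to the C5 hydroxyl delivers oxygen to the alkene face on its own side, fixing C3 as R, and the same hydroxyl then opens epoxide 10 at the allylic carbon with inversion, fixing C2 as S and giving the all-cis tetrahydrofuran.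

Step 7
Reactants: 12 acrolein; 13 benzoic anhydride
Product: 14 prop-2-ene-1,1-diyl dibenzoate
Conditions: FeCl3 (2 mol %), CH2Cl2, 0 °C to rt
Reagents that add atoms: none
Why: Lewis-acid-catalysed acylal formation (addition of an anhydride across an aldehyde C=O), which is clean for acrolein and creates no stereocentre.

Step 8
Reactants: 14 prop-2-ene-1,1-diyl dibenzoate; 15 ethanol
Product: 17 (3S,4R)-4-hydroxypent-1-en-3-yl benzoate, via acetaldehyde 16 (not isolated)
Conditions: [Ir(cod)Cl]2 (2.5 mol %), SEGPHOS (5 mol %), 4-cyano-3-nitrobenzoic acid (10 mol %), K3PO4 (cat.), THF, 90 °C, sealed tube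
Reagents that add atoms: none
Why: Iridium-catalysed transfer-hydrogenative carbonyl (α-benzoyloxy)allylation (Krische type), in which ethanol is dehydrogenated to acetaldehyde 16 and this is captured by the (E)-γ-benzoyloxy-allyl iridium species through a closed chair transition state, giving the anti-diol monobenzoate with the benzoate on the allylic oxygen and the absolute configuration (3S,4R) set by the ligand.

Step 9
Reactants: 11 (2S,3R,3aR,7aR)-2-ethenyl-3-hydroxy-2,3,3a,7a-tetrahydro-5H-furo[3,2-b]pyran-5-one; 17 (3S,4R)-4-hydroxypent-1-en-3-yl benzoate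
Product: 18 (1E,3S,4R)-4-hydroxy-1-[(2S,3R,3aR,7aR)-3-hydroxy-5-oxo-2,3,3a,7a-tetrahydro-5H-furo[3,2-b]pyran-2-yl]pent-1-en-3-yl benzoate (CNP0140142.1)
Conditions: second-generation Hoveyda–Grubbs catalyst RuCl2(H2IMes)(=CH-C6H4-2-OiPr) (10 mol %), 17 (4 equiv), CH2Cl2, 40 °C
Reagents that add atoms: none
Why: Olefin cross-metathesis, in which both partners are allylic-oxygenated terminal alkenes that homodimerise slowly, so an excess of 17 drives the cross product, formed as the favoured E-alkene, while the conjugated lactone alkene is inert and no stereocentre is touched.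

**Compound list**

1 | furfural (furan-2-carbaldehyde) | O=Cc1ccco1 | starting material
2 | but-1-en-3-yne (vinylacetylene) | C=CC#C | starting material
3 | zinc acetylide: methyl(but-3-en-1-yn-1-yl)zinc | C[Zn]C#CC=C | intermediate
4 | (1R)-1-(furan-2-yl)pent-4-en-2-yn-1-ol | O[C@H](C#CC=C)c1ccco1 | intermediate
5 | ring-opened Z-keto-enal: (2Z,5R)-5-hydroxy-4-oxonona-2,8-dien-6-ynal | O=C/C=C\C(=O)[C@H](O)C#CC=C | intermediate
6 | (2R,6RS)-2-(but-3-en-1-yn-1-yl)-6-hydroxy-2H-pyran-3(6H)-one (anomer mixture) | O=C1C=CC(O)O[C@@H]1C#CC=C | intermediate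
7 | (6R)-6-(but-3-en-1-yn-1-yl)-2H-pyran-2,5(6H)-dione | O=C1C=CC(=O)O[C@@H]1C#CC=C | intermediate
8 | (5R,6R)-6-(but-3-en-1-yn-1-yl)-5-hydroxy-5,6-dihydro-2H-pyran-2-one (cis) | O[C@@H]1C=CC(=O)O[C@@H]1C#CC=C | intermediate
9 | (5R,6R)-6-[(1Z)-buta-1,3-dien-1-yl]-5-hydroxy-5,6-dihydro-2H-pyran-2-one | O[C@@H]1C=CC(=O)O[C@@H]1/C=C\C=C | intermediate
10 | cis-vinyl epoxide: (5R,6S)-6-[(2R,3R)-3-ethenyloxiran-2-yl]-5-hydroxy-5,6-dihydro-2H-pyran-2-one | O[C@@H]1C=CC(=O)O[C@@H]1[C@@H]2O[C@@H]2C=C | intermediate
11 | (2S,3R,3aR,7aR)-2-ethenyl-3-hydroxy-2,3,3a,7a-tetrahydro-5H-furo[3,2-b]pyran-5-one (all-cis) | C=C[C@@H]1O[C@@H]2C=CC(=O)O[C@@H]2[C@@H]1O | intermediate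
12 | acrolein | C=CC=O | starting material
13 | benzoic anhydride | O=C(OC(=O)c1ccccc1)c1ccccc1 | starting material
14 | prop-2-ene-1,1-diyl dibenzoate | C=CC(OC(=O)c1ccccc1)OC(=O)c1ccccc1 | intermediate
15 | ethanol | CCO | starting material
16 | acetaldehyde | CC=O | intermediate
17 | (3S,4R)-4-hydroxypent-1-en-3-yl benzoate (anti) | C[C@@H](O)[C@H](C=C)OC(=O)c1ccccc1 | intermediate
18 | (1E,3S,4R)-4-hydroxy-1-[(2S,3R,3aR,7aR)-3-hydroxy-5-oxo-2,3,3a,7a-tetrahydro-5H-furo[3,2-b]pyran-2-yl]pent-1-en-3-yl benzoate | C[C@@H](O)[C@H](/C=C/[C@@H]1O[C@@H]2C=CC(=O)O[C@@H]2[C@@H]1O)OC(=O)c1ccccc1 | target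

**Step count**

Total: 9 steps. Longest linear sequence: 7 steps (steps 1 to 6, then 9).

**Steps most likely to fail, with fallbacks**

Step 6 (epoxidation and ring closure in one flask). The cis-vinyl epoxide 10 may rearrange or be opened by the peroxide or tert-butanol instead of closing 5-endo, or the facial selectivity may be low. The fallback sets out from 9 and comes back at 11. A trace of iodine in daylight (CH2Cl2, rt) equilibrates the Z-diene to (5R,6R)-6-[(1E)-buta-1,3-dien-1-yl]-5-hydroxy-5,6-dihydro-2H-pyran-2-one F1. VO(acac)2 and t-BuOOH, with oxygen again delivered from the side of the C5 hydroxyl, then give the trans-vinyl epoxide (5R,6S)-6-[(2R,3S)-3-ethenyloxiran-2-yl]-5-hydroxy-5,6-dihydro-2H-pyran-2-one F2, which is isolated on buffered silica (an epimeric epoxide, if formed, is removed here). Pd(PPh3)4 (5 mol %, THF, rt; zerovalent palladium) ionises F2 with inversion to a π-allyl complex, and the C5 oxygen attacks the near allyl terminus with a second inversion. The net retention turns the trans epoxide into the same all-cis 11, and the closure is an attack on a π-allyl unit, no longer a strained 5-endo substitution.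

Step 9 (cross-metathesis). Two hindered allylic-oxygenated alkenes may couple slowly, 17 may homodimerise, or the allylic benzoate may isomerise. The fallback sets out from 11 and comes back at 18, and builds the alkene by carbonyl olefination.
- TESCl and imidazole give the 3-O-triethylsilyl ether of the core F3.
- OsO4 (cat.), NaIO4 and 2,6-lutidine in dioxane/water cut the vinyl group to the 3-O-triethylsilyl core 2-carbaldehyde F4.
- The stabilised ylide (3R)-3-(tert-butyldimethylsilyloxy)-1-(triphenylphosphoranylidene)butan-2-one F5, made from the TBS ether of methyl (R)-lactate and Ph3P=CH2, adds to F4 to give the E-enone bis-silyl ether F6.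
- Reagent-controlled reduction with a CBS oxazaborolidine and catecholborane gives the 3S allylic alcohol bis-silyl ether F7.
- BzCl and pyridine give the bis-silyl ether of the target F8, and HF·pyridine removes both silyl groups under non-basic conditions, so the benzoate cannot migrate, giving 18.

Step 4 (ketone reduction). The slim alkynyl group may give poor cis selectivity, and the propargylic C6–H of 7 can enolise; steps 3 and 4 are therefore run cold and without storing 7. The fallback sets out from 7 and comes back at 8. If hydride reduction gives mainly the trans alcohol (5S,6R)-6-(but-3-en-1-yn-1-yl)-5-hydroxy-5,6-dihydro-2H-pyran-2-one F9, Mitsunobu esterification with formic acid (PPh3, DIAD, THF, 0 °C) inverts C5 to the cis formate (5R,6R)-6-(but-3-en-1-yn-1-yl)-6-oxo-3,6-dihydro-2H-pyran-3-yl formate, drawn as (5R,6R)-5-(formyloxy)-6-(but-3-en-1-yn-1-yl)-5,6-dihydro-2H-pyran-2-one F10. Mild methanolysis (NaHCO3, MeOH, 0 °C) then gives 8; the centre is set by invertive substitution, not by hydride delivery.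

**Further compounds**

F1 | step 6 | (5R,6R)-6-[(1E)-buta-1,3-dien-1-yl]-5-hydroxy-5,6-dihydro-2H-pyran-2-one | O[C@@H]1C=CC(=O)O[C@@H]1/C=C/C=C
F2 | step 6 | (5R,6S)-6-[(2R,3S)-3-ethenyloxiran-2-yl]-5-hydroxy-5,6-dihydro-2H-pyran-2-one (trans epoxide) | O[C@@H]1C=CC(=O)O[C@@H]1[C@@H]2O[C@H]2C=C
F3 | step 9 | 3-O-triethylsilyl ether of the core (ring configuration as in 11) | C=C[C@@H]1O[C@@H]2C=CC(=O)O[C@@H]2[C@@H]1O[Si](CC)(CC)CC
F4 | step 9 | 3-O-triethylsilyl core 2-carbaldehyde (ring configuration as in 11) | O=C[C@@H]1O[C@@H]2C=CC(=O)O[C@@H]2[C@@H]1O[Si](CC)(CC)CC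
F5 | step 9 | (3R)-3-(tert-butyldimethylsilyloxy)-1-(triphenylphosphoranylidene)butan-2-one | C[C@@H](O[Si](C)(C)C(C)(C)C)C(=O)C=P(c1ccccc1)(c1ccccc1)c1ccccc1
F6 | step 9 | E-enone bis-silyl ether (ring configuration as in 11, side-chain carbinol R) | C[C@@H](O[Si](C)(C)C(C)(C)C)C(=O)/C=C/[C@@H]1O[C@@H]2C=CC(=O)O[C@@H]2[C@@H]1O[Si](CC)(CC)CC
F7 | step 9 | 3S allylic alcohol bis-silyl ether (ring configuration as in 11) | C[C@@H](O[Si](C)(C)C(C)(C)C)[C@@H](O)/C=C/[C@@H]1O[C@@H]2C=CC(=O)O[C@@H]2[C@@H]1O[Si](CC)(CC)CC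
F8 | step 9 | bis-silyl ether of the target (ring O-triethylsilyl, side-chain O-tert-butyldimethylsilyl) | C[C@@H](O[Si](C)(C)C(C)(C)C)[C@H](/C=C/[C@@H]1O[C@@H]2C=CC(=O)O[C@@H]2[C@@H]1O[Si](CC)(CC)CC)OC(=O)c1ccccc1
F9 | step 4 | (5S,6R)-6-(but-3-en-1-yn-1-yl)-5-hydroxy-5,6-dihydro-2H-pyran-2-one (trans) | O[C@H]1C=CC(=O)O[C@@H]1C#CC=C
F10 | step 4 | (5R,6R)-5-(formyloxy)-6-(but-3-en-1-yn-1-yl)-5,6-dihydro-2H-pyran-2-one (cis formate) | O=CO[C@@H]1C=CC(=O)O[C@@H]1C#CC=C
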